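**Plan**

1. Locants: benzoxepine O1, C2, C3(=CH2), C4=C5, C5a–C9a; acyl chain C1 (C=O) to C18. The retrosynthesis cuts, in order, C9–C10 of the acyl chain, the ester O–C1 bond, and (after CH2OH ⇒ CO2Me at C7) the oxepine ring at C4=C5 and O1–C2.
2. Forward: the seven-membered oxepine ring is closed first, in one flask, on a salicylaldehyde that carries C7 as a methyl ester (O1–C2 by phenoxide allylation, C4=C5 by intramolecular Wittig; the C3 methylidene comes in with the four-carbon phosphonium reagent). The C7 ester is then reduced and acylated with the C1–C9 bromo acid, and C10–C18 is joined last.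
3. Enabling feature: C9 and C10 are both unbranched primary CH2 carbons, flanked only by CH2 groups, eight CH2 units from the ester C1=O and remote from the ring. In the simplest precursors both are primary bromides (like, electrophilic polarity), so magnesium reverses the polarity of C10 and copper joins it to C9–Br.
4. A closed-shell Cu(I)/Cu(III) union is preferred to a decarboxylative or other radical union of C9 and C10, because a primary alkyl radical would add to the C3(=CH2)–C4=C5 diene. The cuprate should leave that diene, the O1–C2 allyl aryl ether and the C7 benzylic ester alone.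
5. Stereochemistry: the target has no stereocentre; the only geometric element, the cis C4=C5 bond, is enforced by the seven-membered ring in the Wittig closure.

Key step: step 5

**Route**

Step 1
Reactants: 1 3-bromo-2-(bromomethyl)prop-1-ene; 2 triphenylphosphine
Product: 3 [2-(bromomethyl)prop-2-en-1-yl]triphenylphosphonium bromide
Conditions: 1 (1.5 equiv), 2 (1.0 equiv), toluene, rt; precipitated salt filtered off
Reagents that add atoms: none
Why: Phosphine quaternisation (SN2 at one allylic C–Br of the symmetric dibromide) should stop at the mono-salt, because this salt precipitates from toluene and 1 is in excess.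

Step 2
Reactants: 3 [2-(bromomethyl)prop-2-en-1-yl]triphenylphosphonium bromide; 4 methyl 3-formyl-4-hydroxybenzoate
Product: 6 methyl 3-methylidene-2,3-dihydro-1-benzoxepine-7-carboxylate, via aryloxyallylphosphonium bromide 5 (not isolated)
Conditions: K2CO3 (3 equiv), 18-crown-6 (10 mol %), MeCN (0.05 M), rt then 60 °C
Reagents that add atoms: none
Why: Williamson O-allylation of the phenoxide (SN2 and SN2′ lead to the same ether 5) should be followed on warming by carbonate-mediated formation of the semi-stabilised allylic ylide and intramolecular Wittig olefination of the ortho formyl group, a tandem annulation known for salicylaldehydes with ω-bromoalkylphosphonium salts; the seven-membered ring allows only the cis C4=C5 alkene.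

Step 3
Reactants: 6 methyl 3-methylidene-2,3-dihydro-1-benzoxepine-7-carboxylate
Product: 7 (3-methylidene-2,3-dihydro-1-benzoxepin-7-yl)methanol
Conditions: DIBAL-H (2.5 equiv), CH2Cl2, −78 → −20 °C; aq Rochelle salt
Reagents that add atoms: none
Why: DIBAL-H reduction of the aryl methyl ester should give the primary benzylic alcohol, since a hydride donor at low temperature does not touch the unactivated diene or the allyl aryl ether.

Step 4
Reactants: 7 (3-methylidene-2,3-dihydro-1-benzoxepin-7-yl)methanol; 8 9-bromononanoic acid
Product: 9 (3-methylidene-2,3-dihydro-1-benzoxepin-7-yl)methyl 9-bromononanoate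
Conditions: DCC (1.1 equiv), DMAP (10 mol %), CH2Cl2, 0 °C → rt
Reagents that add atoms: none
Why: Steglich esterification acylates the primary alcohol under neutral conditions, which avoids acid that could ionise the p-alkoxybenzylic position or isomerise the exocyclic diene, and the primary bromide is a spectator.

Step 5
Reactants: 9 (3-methylidene-2,3-dihydro-1-benzoxepin-7-yl)methyl 9-bromononanoate; 10 nonylmagnesium bromide
Product: 11 (3-methylidene-2,3-dihydro-1-benzoxepin-7-yl)methyl octadecanoate
Conditions: Li2CuCl4 (3 mol %), NMP (4 equiv), THF, −20 → 0 °C, 10 (1.2 equiv, 1.0 M in Et2O) added over 1 h; aq NH4Cl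
Reagents that add atoms: none
Why: Transmetalation of 10 to copper gives a magnesium dinonylcuprate(I), which displaces bromide at the primary C9 of 9 by SN2 oxidative addition to a trialkylcopper(III) that reductively eliminates the C9–C10 bond and returns copper(I). The closest known reaction type is the copper-catalysed Kumada-type cross-coupling of alkyl Grignard reagents with primary alkyl bromides in THF/NMP, which is known to spare ester groups. No ring is closed and no stereocentre is formed; both carbons come from primary bromides of like polarity and magnesium supplies the polarity reversal at C10. The step needs chemoselectivity for C9–Br over the benzylic ester carbonyl, the O1–C2 allyl aryl ether and the C3(=CH2)–C4=C5 diene. This should be secured by the unhindered primary bromide eight CH2 groups from C1, by slow addition of 10 at −20 to 0 °C with NMP so that cuprate alkylation outruns carbonyl addition and allylic displacement, and by the closed-shell Cu(I)/Cu(III) path, which generates no free alkyl radical able to add to the diene.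

**Compound list**

1 | 3-bromo-2-(bromomethyl)prop-1-ene | C=C(CBr)CBr | starting material
2 | triphenylphosphine | c1ccc(cc1)P(c1ccccc1)c1ccccc1 | starting material
3 | [2-(bromomethyl)prop-2-en-1-yl]triphenylphosphonium bromide | C=C(CBr)C[P+](c1ccccc1)(c1ccccc1)c1ccccc1.[Br-] | intermediate
4 | methyl 3-formyl-4-hydroxybenzoate | COC(=O)c1ccc(O)c(C=O)c1 | starting material
5 | {2-[(2-formyl-4-(methoxycarbonyl)phenoxy)methyl]prop-2-en-1-yl}triphenylphosphonium bromide | COC(=O)c1ccc(OCC(=C)C[P+](c2ccccc2)(c2ccccc2)c2ccccc2)c(C=O)c1.[Br-] | intermediate
6 | methyl 3-methylidene-2,3-dihydro-1-benzoxepine-7-carboxylate | C=C1C=Cc2cc(C(=O)OC)ccc2OC1 | intermediate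
7 | (3-methylidene-2,3-dihydro-1-benzoxepin-7-yl)methanol | C=C1C=Cc2cc(CO)ccc2OC1 | intermediate
8 | 9-bromononanoic acid | OC(=O)CCCCCCCCBr | starting material
9 | (3-methylidene-2,3-dihydro-1-benzoxepin-7-yl)methyl 9-bromononanoate | C=C1C=Cc2cc(COC(=O)CCCCCCCCBr)ccc2OC1 | intermediate
10 | nonylmagnesium bromide | CCCCCCCCC[Mg]Br | starting material
11 | (3-methylidene-2,3-dihydro-1-benzoxepin-7-yl)methyl octadecanoate | C=C1C=Cc2cc(COC(=O)CCCCCCCCCCCCCCCCC)ccc2OC1 | target

**Count**

Total steps: 5. Longest linear sequence: 5 steps (1 → 3 → 6 → 7 → 9 → 11).

**Steps most likely to fail**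

Step 5. The Grignard reagent may add to the benzylic ester carbonyl faster than the cuprate alkylates C9–Br. Copper may also mediate displacement of the aryloxide at the allylic C2 (or SN2′ attack at the methylidene), and bromine–magnesium exchange may lead to homocoupling. The fallback sets out from 9 and comes back at 11. It replaces the carbanion by a neutral boron nucleophile in an alkyl–alkyl Suzuki–Miyaura coupling. Non-1-ene is hydroborated with 9-BBN-H (THF, rt) to 9-nonyl-9-borabicyclo[3.3.1]nonane F1, and this borane is coupled with 9 under Pd(OAc)2/PCy3, K3PO4·H2O, THF, rt, which should give 11 directly. The point to watch there is ionisation of the allyl aryl ether by palladium(0), which the bulky bis-phosphine complex and room temperature should hold back.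

Step 2. The ylide may react between molecules and give oligomers with trans alkenes that cannot close the ring. It may also isomerise to the vinylphosphonium salt, or the phosphonium salt may be hydrolysed by wet carbonate before ring closure. The fallback sets out from 4 and comes back at 6. It closes the ring through the C4–C5 single bond and makes the alkene by elimination. Phenol 4 is O-alkylated with an excess of 1 (K2CO3, acetone, rt) to methyl 4-{[2-(bromomethyl)prop-2-en-1-yl]oxy}-3-formylbenzoate F2. Zinc dust in THF/aq NH4Cl (intramolecular Barbier allylation) should then close the seven-membered ring to racemic methyl 5-hydroxy-3-methylidene-2,3,4,5-tetrahydro-1-benzoxepine-7-carboxylate F3. MsCl/Et3N (CH2Cl2, 0 °C) should give racemic methyl 5-(methanesulfonyloxy)-3-methylidene-2,3,4,5-tetrahydro-1-benzoxepine-7-carboxylate F4, and DBU should eliminate toward C4, the only carbon with a β-hydrogen, to give 6.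

Step 4. Acyl transfer may stall through O→N migration of the O-acylisourea to the N-acylurea, and the electron-rich benzylic alcohol may ionise or the diene isomerise if acid builds up. The fallback sets out from 7 and comes back at 9. It is a Mitsunobu esterification (PPh3, DIAD, acid 8, THF, 0 °C), which activates the alcohol as its oxyphosphonium ion instead of activating the acid. It makes no compound outside the list (F0).

**Further compounds**

F1 | step 5 | 9-nonyl-9-borabicyclo[3.3.1]nonane | CCCCCCCCCB1C2CCCC1CCC2
F2 | step 2 | methyl 4-{[2-(bromomethyl)prop-2-en-1-yl]oxy}-3-formylbenzoate | COC(=O)c1ccc(OCC(=C)CBr)c(C=O)c1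
F3 | step 2 | racemic methyl 5-hydroxy-3-methylidene-2,3,4,5-tetrahydro-1-benzoxepine-7-carboxylate | C=C1CC(O)c2cc(C(=O)OC)ccc2OC1
F4 | step 2 | racemic methyl 5-(methanesulfonyloxy)-3-methylidene-2,3,4,5-tetrahydro-1-benzoxepine-7-carboxylate | C=C1CC(OS(C)(=O)=O)c2cc(C(=O)OC)ccc2OC1
F0 | step 4 | none | none
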